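| flask | electrophile | nucleophile | remark | time |
|---|---|---|---|---|
| green | 0.056 M | 0.98 equiv (fed, over 2.5 min) | run made earlier |  |
| grey | 0.056 M | 1.4 equiv (fed, over 2.5 min) | run made earlier |  |
| maple | 0.056 M | 1.20 equiv (fed, over 2.5 min) |  | 8.0 min |
| ash | 0.056 M | 1.80 equiv (fed, over 2.5 min) |  | 8.0 min |

- green (time / min: electrophile / %, product / %): 0.333: 101.1, 0; 0.500: 100.6, 0; 0.833: 98.8, 2.6; 1.33: 97.5, 3.4; 2.50: 90.9, 10.3; 4.00: 82.8, 16.6
- grey (time / min: electrophile / %, product / %): 0.667: 99.3, 0; 1.33: 96.5, 3.8; 2.00: 93.2, 6.6; 2.50: 87.8, 11.3; 3.00: 84.8, 15.2; 4.00: 77.6, 21.8

(each reading ± 1 percentage point)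

- the numbers in the tables scatter with a standard deviation of 1 percentage point

- part of the electrophile that has reacted at the end, maple
- part of the electrophile that has reacted at the end, ash
- what raising the equivalents of nucleophile from its lowest to its highest value here does to the part of the electrophile that has reacted (changes below 5 percentage points count as none) (no change / it rises / it falls)

At 4.00 min the grey run keeps less electrophile than the green run, 77.6% against 82.8%, which raises the question of whether equivalents and time can be joined in one measure. A steady feed gives the same area under the nucleophile curve as the whole charge added at mid-feed, and in maple and ash that feed fills about a third of the time, so each flask counts 6.75 min at full charge.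

How fast does that charge work? Taking the mean nucleophile as the charge less half the conversion, and dividing the logarithm of the electrophile's fall by that mean and the time, green gives 0.0768 min⁻¹ and grey 0.0716 min⁻¹. One reading's scatter moves green's value by 0.00491 min⁻¹, so the two can share a mean: 0.0742 min⁻¹ for each equivalent, the dose constant, a pseudo-first-order constant of electrophile loss per equivalent of nucleophile.

Solved for the mean, this reckoning gives 39.6% for maple and 53.6% for ash, a rise of 14 points. The correction for nucleophile used is 16.5% of maple's charge, the error to watch.

The forecast is lower, 37% for maple and 51% for ash, and of raising the equivalents it says it rises: “More nucleophile clearly raises conversion at a fixed time”.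

The flasks give 34.1% for maple and 47.5% for ash, and of raising the equivalents from the lowest to the highest value the answer is it rises, by 13 points, so the forecast holds.

    electrophile + nucleophile → acid set free + product (k = 0.0334 L mol⁻¹ s⁻¹)
    nucleophile + acid set free ⇌ protonated nucleophile, settled at all times (K = 2200 L mol⁻¹)
    nucleophile ⇌ dormant form (K = 0.430, k = 0.0411 s⁻¹)
    nucleophile + acid set free ⇌ idle adduct, settled at all times (K = 127 L mol⁻¹)

In maple at 8.00 min, free nucleophile is 30.4% of its charge, less than the 71.5% that product formation would leave, with protonated nucleophile at 0.0177 M, dormant form at 0.00894 M and idle adduct at 0.00102 M beside it. Maple's result, put back through the same mean, gives a dose constant of 0.0601 min⁻¹, below the 0.0742 min⁻¹ read at 4.00 min.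

A neighbour flask repeats ash with 0.034 M of electrophile, the equivalents and the time held; the dose constant, taken in proportion to the electrophile concentration, becomes 0.0450 min⁻¹ there, which gives 38.7%. That neighbour flask gives 36.0%.

(The data are calculated on assumed constants; noise was put on by code.)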